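**Assumption:** the olefin geometry of metathesis product 14 is left open (E major, drawn as E), because that double bond is hydrogenated in the last step.

## Retrosynthetic overview

1. Target 15 comes from 14 by one hydrogenation that saturates C4=C5 and removes both benzyl ethers; the C2 acetate is already in place.
2. C4=C5 is made by cross-metathesis of homoallylic acetate 10 with 10-(benzyloxy)dec-1-ene 13.
3. The key C2–C3 bond and the (R)-carbinol come from a Brown asymmetric allylboration of arylacetaldehyde 7.
4. Aldehyde 7 comes from 3,5-dimethoxybenzaldehyde 1 by mono-demethylation, benzylation, methylenation, hydroboration–oxidation and Dess–Martin oxidation.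
5. No ring is formed; the benzene ring is bought intact.

## Route

Step 1
Reactants: 1 3,5-dimethoxybenzaldehyde
Product: 2 3-hydroxy-5-methoxybenzaldehyde
Conditions: NaSEt (3 equiv), DMF, 150 °C, 1.5 h; then 1 M HCl
Reagents that add atoms: none
Why: Thiolate SN2 cleavage of an aryl methyl ether stops after one methyl because the resulting phenoxide deactivates the ring towards a second cleavage, and the aldehyde only forms a reversible hemithioacetal.

Step 2
Reactants: 2 3-hydroxy-5-methoxybenzaldehyde
Product: 3 3-(benzyloxy)-5-methoxybenzaldehyde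
Conditions: BnBr (1.2 equiv), K2CO3 (2 equiv), DMF, rt
Reagents that add atoms: benzyl bromide, BrCc1ccccc1
Why: Williamson ether synthesis on the only acidic OH; the non-enolisable aldehyde is inert to K2CO3.

Step 3
Reactants: 3 3-(benzyloxy)-5-methoxybenzaldehyde
Product: 4 1-(benzyloxy)-3-ethenyl-5-methoxybenzene
Conditions: Ph3PCH3Br (1.5 equiv), KOtBu (1.4 equiv), THF, 0 °C to rt
Reagents that add atoms: methyltriphenylphosphonium bromide, C[P+](c1ccccc1)(c1ccccc1)c1ccccc1.[Br-] (its CH2 carbon)
Why: Wittig methylenation of an aromatic aldehyde is dependable, and the ethers do not react with the ylide.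

Step 4
Reactants: 4 1-(benzyloxy)-3-ethenyl-5-methoxybenzene
Product: 6 2-[3-(benzyloxy)-5-methoxyphenyl]ethan-1-ol, via B-alkyl-9-BBN adduct 5 (not isolated)
Conditions: 9-BBN (1.5 equiv), THF, 0 °C to rt; then 3 M NaOH, 30% H2O2, 0 °C to rt
Reagents that add atoms: hydrogen peroxide, OO (oxygen of the new OH); 9-borabicyclo[3.3.1]nonane, B1C2CCCC1CCC2 (boron cage, in intermediate 5 only)
Why: Brown hydroboration–oxidation with the bulky 9-BBN places boron on the terminal styrene carbon (anti-Markovnikov, >98:2), and the C–B bond is oxidised with retention to the primary alcohol.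

Step 5
Reactants: 6 2-[3-(benzyloxy)-5-methoxyphenyl]ethan-1-ol
Product: 7 2-[3-(benzyloxy)-5-methoxyphenyl]acetaldehyde
Conditions: Dess–Martin periodinane (1.2 equiv), CH2Cl2, 0 °C to rt, 1 h; crude aldehyde used at once
Reagents that add atoms: none
Why: Dess–Martin oxidation stops at the aldehyde under mild, base-free conditions, which suits an enolisable arylacetaldehyde that is carried on without storage.

Step 6
Reactants: 7 2-[3-(benzyloxy)-5-methoxyphenyl]acetaldehyde
Product: 9 (2R)-1-[3-(benzyloxy)-5-methoxyphenyl]pent-4-en-2-ol, via diisopinocampheylborinate ester 8 (not isolated)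
Conditions: (+)-Ipc2BOMe (enantiomer made from (−)-α-pinene, 1.5 equiv), allylMgBr (1.4 equiv), Et2O, 0 °C to rt; then 7, −78 °C, 3 h; then 3 M NaOH, 30% H2O2, rt
Reagents that add atoms: allylmagnesium bromide, C=CC[Mg]Br (the three allyl carbons, delivered through the B-allylborane made in the flask); (+)-B-methoxydiisopinocampheylborane, COB([C@H]1C[C@H]2C[C@@H]([C@@H]1C)C2(C)C)[C@H]1C[C@H]2C[C@@H]([C@@H]1C)C2(C)C (boron and isopinocampheyl groups, in intermediate 8 only)
Why: Brown asymmetric allylboration, a carbonyl allylation through a closed chair transition state in which the isopinocampheyl groups derived from (−)-α-pinene direct the allyl group to the Re face of the aldehyde, sets C2 as (R) (typically ≥90% ee) at −78 °C, where the allylborane adds faster than the aldehyde enolises.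

Step 7
Reactants: 9 (2R)-1-[3-(benzyloxy)-5-methoxyphenyl]pent-4-en-2-ol
Product: 10 (2R)-1-[3-(benzyloxy)-5-methoxyphenyl]pent-4-en-2-yl acetate
Conditions: Ac2O (2 equiv), pyridine (3 equiv), DMAP (5 mol%), CH2Cl2, 0 °C to rt
Reagents that add atoms: acetic anhydride, CC(=O)OC(C)=O
Why: DMAP-catalysed O-acylation leaves the C2–O bond untouched, so configuration is retained, and it puts the acetate on before any other hydroxyl exists.

Step 8
Reactants: 11 dec-9-en-1-ol
Product: 13 10-(benzyloxy)dec-1-ene, via sodium dec-9-en-1-olate 12 (not isolated)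
Conditions: NaH (1.3 equiv), THF/DMF, 0 °C; then BnBr (1.2 equiv), Bu4NI (5 mol%), rt
Reagents that add atoms: benzyl bromide, BrCc1ccccc1; sodium hydride, [Na+].[H-] (sodium, in intermediate 12 only)
Why: Williamson etherification of a primary alkoxide with benzyl bromide is near quantitative, and the terminal alkene is inert.

Step 9
Reactants: 10 (2R)-1-[3-(benzyloxy)-5-methoxyphenyl]pent-4-en-2-yl acetate; 13 10-(benzyloxy)dec-1-ene (3 equiv)
Product: 14 (2R)-13-(benzyloxy)-1-[3-(benzyloxy)-5-methoxyphenyl]tridec-4-en-2-yl acetate (E/Z mixture)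
Conditions: second-generation Grubbs catalyst RuCl2(=CHPh)(PCy3)(H2IMes) (5 mol%), 1,4-benzoquinone (10 mol%), CH2Cl2, 40 °C, argon sweep
Reagents that add atoms: none
Why: Olefin cross-metathesis of two terminal alkenes is driven by loss of ethene and pushed to the cross product by the excess of the cheap partner, while benzoquinone suppresses ruthenium hydride double-bond migration; the stereocentre is not involved.

Step 10
Reactants: 14 (2R)-13-(benzyloxy)-1-[3-(benzyloxy)-5-methoxyphenyl]tridec-4-en-2-yl acetate
Product: 15 (2R)-13-hydroxy-1-(3-hydroxy-5-methoxyphenyl)tridecan-2-yl acetate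
Conditions: H2 (1 atm), 10% Pd/C, EtOAc/EtOH (1:1), rt
Reagents that add atoms: none
Why: Catalytic hydrogenation saturates the olefin and hydrogenolyses the aryl and alkyl benzyl ethers in one operation, while the homobenzylic secondary acetate and its stereocentre are untouched.

## Compound list

1 | 3,5-dimethoxybenzaldehyde | COc1cc(C=O)cc(OC)c1 | starting material
2 | 3-hydroxy-5-methoxybenzaldehyde | COc1cc(O)cc(C=O)c1 | intermediate
3 | 3-(benzyloxy)-5-methoxybenzaldehyde | COc1cc(OCc2ccccc2)cc(C=O)c1 | intermediate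
4 | 1-(benzyloxy)-3-ethenyl-5-methoxybenzene | COc1cc(OCc2ccccc2)cc(C=C)c1 | intermediate
5 | 9-{2-[3-(benzyloxy)-5-methoxyphenyl]ethyl}-9-borabicyclo[3.3.1]nonane | COc1cc(OCc2ccccc2)cc(CCB2C3CCCC2CCC3)c1 | intermediate (not isolated)
6 | 2-[3-(benzyloxy)-5-methoxyphenyl]ethan-1-ol | COc1cc(OCc2ccccc2)cc(CCO)c1 | intermediate
7 | 2-[3-(benzyloxy)-5-methoxyphenyl]acetaldehyde | COc1cc(OCc2ccccc2)cc(CC=O)c1 | intermediate
8 | (2R)-1-[3-(benzyloxy)-5-methoxyphenyl]pent-4-en-2-yl diisopinocampheylborinate (isopinocampheyl groups from (−)-α-pinene) | COc1cc(OCc2ccccc2)cc(C[C@@H](CC=C)OB([C@H]2C[C@H]3C[C@@H]([C@@H]2C)C3(C)C)[C@H]2C[C@H]3C[C@@H]([C@@H]2C)C3(C)C)c1 | intermediate (not isolated)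
9 | (2R)-1-[3-(benzyloxy)-5-methoxyphenyl]pent-4-en-2-ol | COc1cc(OCc2ccccc2)cc(C[C@@H](CC=C)O)c1 | intermediate
10 | (2R)-1-[3-(benzyloxy)-5-methoxyphenyl]pent-4-en-2-yl acetate | COc1cc(OCc2ccccc2)cc(C[C@@H](CC=C)OC(C)=O)c1 | intermediate
11 | dec-9-en-1-ol | C=CCCCCCCCCO | starting material
12 | sodium dec-9-en-1-olate | C=CCCCCCCCC[O-].[Na+] | intermediate (not isolated)
13 | 10-(benzyloxy)dec-1-ene | C=CCCCCCCCCOCc1ccccc1 | intermediate
14 | (2R)-13-(benzyloxy)-1-[3-(benzyloxy)-5-methoxyphenyl]tridec-4-en-2-yl acetate (E/Z mixture, E isomer drawn) | COc1cc(OCc2ccccc2)cc(C[C@@H](C/C=C/CCCCCCCCOCc2ccccc2)OC(C)=O)c1 | intermediate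
15 | (2R)-13-hydroxy-1-(3-hydroxy-5-methoxyphenyl)tridecan-2-yl acetate | COc1cc(O)cc(C[C@@H](CCCCCCCCCCCO)OC(C)=O)c1 | target

## Summary

Total step count: 10.
Longest linear sequence: 9 steps (steps 1 to 7, then 9 and 10); step 8 is a one-step side branch.

The three steps most likely to fail:

**Step 1 (mono-demethylation next to a free aldehyde).** The hot thiolate can give lower yields through aldehyde side reactions or some double demethylation. The fallback sets out from 1 and comes back at 6, moving the demethylation to a stage with no aldehyde present. Wittig methylenation of 1 (Ph3PCH3Br, KOtBu, THF) gives 1-ethenyl-3,5-dimethoxybenzene F1. Hydroboration with 9-BBN gives 9-[2-(3,5-dimethoxyphenyl)ethyl]-9-borabicyclo[3.3.1]nonane F2 (not isolated), which NaOH/H2O2 oxidises to 2-(3,5-dimethoxyphenyl)ethan-1-ol F3. NaSEt in DMF at 150 °C then removes one methyl to give 3-(2-hydroxyethyl)-5-methoxyphenol F4. Benzylation of the phenol alone (BnBr, K2CO3, acetone, reflux; the aliphatic alcohol is not deprotonated) gives 6.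

**Step 6 (asymmetric allylation of a labile arylacetaldehyde).** Aldehyde 7 can self-condense before it is trapped, and the ee may fall short of what a single enantiomer needs. Filtering off the magnesium salts and running at −100 °C would be tried first. The fallback sets out from 6 and comes back at 9, so 7 is never isolated. It is an iridium-catalysed transfer-hydrogenative carbonyl allylation from the alcohol oxidation level (Krische): allyl acetate (10 equiv), [Ir(cod)Cl]2 (2.5 mol%), (R)-BINAP (5 mol%), 4-chloro-3-nitrobenzoic acid (10 mol%), Cs2CO3 (20 mol%), THF, 100 °C. The catalyst dehydrogenates 6 to the aldehyde at low concentration and adds an allyl-iridium unit to it under ligand control. I am not certain from memory that (R)-BINAP is the hand that gives (R)-9; this would be confirmed by Mosher ester analysis, and (S)-BINAP used if the sense is reversed. It makes no new compound (entry F0).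

**Step 9 (cross-metathesis).** Homodimerisation, incomplete conversion or double-bond migration (which would scramble the chain length) can lower the yield. The fallback sets out from 10 and comes back at 15, replacing metathesis by an alkyl–alkyl Suzuki–Miyaura coupling. Hydroboration of 10 with 9-BBN (THF, rt; the acetate is inert) gives (2R)-1-[3-(benzyloxy)-5-methoxyphenyl]-5-(9-borabicyclo[3.3.1]nonan-9-yl)pentan-2-yl acetate F5 (not isolated). This is coupled (Pd(OAc)2 4 mol%, PCy3 8 mol%, K3PO4·H2O, THF, rt) with 1-(benzyloxy)-8-bromooctane F6, prepared from 8-bromooctan-1-ol with benzyl 2,2,2-trichloroacetimidate and catalytic TfOH. The product is the saturated (2R)-13-(benzyloxy)-1-[3-(benzyloxy)-5-methoxyphenyl]tridecan-2-yl acetate F7, with the full chain and no olefin. Hydrogenolysis (H2, 10% Pd/C, EtOAc/EtOH) then gives 15.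

## Further compounds

F1 | step 1 | 1-ethenyl-3,5-dimethoxybenzene | COc1cc(C=C)cc(OC)c1
F2 | step 1 | 9-[2-(3,5-dimethoxyphenyl)ethyl]-9-borabicyclo[3.3.1]nonane | COc1cc(CCB2C3CCCC2CCC3)cc(OC)c1
F3 | step 1 | 2-(3,5-dimethoxyphenyl)ethan-1-ol | COc1cc(CCO)cc(OC)c1
F4 | step 1 | 3-(2-hydroxyethyl)-5-methoxyphenol | COc1cc(O)cc(CCO)c1
F0 | step 6 | none | none
F5 | step 9 | (2R)-1-[3-(benzyloxy)-5-methoxyphenyl]-5-(9-borabicyclo[3.3.1]nonan-9-yl)pentan-2-yl acetate | COc1cc(OCc2ccccc2)cc(C[C@@H](CCCB2C3CCCC2CCC3)OC(C)=O)c1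
F6 | step 9 | 1-(benzyloxy)-8-bromooctane | BrCCCCCCCCOCc1ccccc1
F7 | step 9 | (2R)-13-(benzyloxy)-1-[3-(benzyloxy)-5-methoxyphenyl]tridecan-2-yl acetate | COc1cc(OCc2ccccc2)cc(C[C@@H](CCCCCCCCCCCOCc2ccccc2)OC(C)=O)c1
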